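## Retrosynthetic overview

1. 22 ⇐ 21 ⇐ 20: the angelate goes on last, after the C6 hydroxyl is released from a MOM ether.
2. 20 ⇐ 16 (key step): the nine-membered oxacycle (O10, C3–C10) arises from the seven-membered lactone ring (O8, C3–C8) of 16 by shift of the acyl carbon C3 from O8 to O10, a ring expansion by C9–C10. In the same operation C2 closes the 3(2H)-furanone on C3 and the freed O8 closes the α-methylene-γ-lactone on C12.
3. Enabling feature: the syn-1,3-diol array O8–C8–C9–C10–O10, with acyl carbon C3 parked on O8 in a (Z)-unsaturated seven-membered lactone and an acetyl group (C1–C2) on the quaternary carbinol C10.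
4. 16 ⇐ 15 (RCM, C4=C5, Z fixed by the ring) ⇐ 14 (alkyne → acrylate) ⇐ 13 ⇐ 12 ⇐ benzoate 10 + aldehyde 5 (Pd/In allenyl addition, C7–C8 bond).
5. Ring order: oxepinone (RCM) → oxonine by ring expansion → butyrolactone → furanone. Stereocentres: C10 from a Cu–box aldol, C6 from Brown alkoxyallylboration, C7 and C8 by chirality transfer in the allenylindium addition.

Key step: step 11

Remarks:
- C1–C13, O8 and O10 are germacrane-type locants of the target, used only in the text (C1 ketone, C2=C3 furanone enol ether, C4=C5, C6 ester carbinol, C7, C8 lactone carbinol, C9, C10 quaternary carbinol, C11=C13 methylene, C12 lactone carbonyl).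
- O-silyl, O-boryl and O-metal forms of a product that are cleaved in the work-up are not numbered separately; what they release is listed under "Set free".
- Assumption: the Cu(II)–bis(oxazoline) aldol shows the same facial preference with butane-2,3-dione as with pyruvate esters, and 3-(methoxymethoxy)prop-1-ene is purchased (otherwise one step from allyl alcohol).

## Route

Step 1
Reactants: 1 S-ethyl ethanethioate
Product: 2 1-(ethylsulfanyl)-1-[(trimethylsilyl)oxy]ethene
Conditions: LDA, THF, −78 °C; TMSCl, −78 °C → rt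
Reagents that add atoms: chlorotrimethylsilane C[Si](C)(C)Cl
Why: Kinetic enolisation of the thioester and O-silylation give the silyl ketene acetal, the standard donor for Mukaiyama aldol additions.

Step 2
Reactants: 2 1-(ethylsulfanyl)-1-[(trimethylsilyl)oxy]ethene, 3 butane-2,3-dione
Product: 4 S-ethyl (3R)-3-hydroxy-3-methyl-4-oxopentanethioate
Conditions: [Cu((R,R)-t-Bu-box)](OTf)2 (10 mol%), THF, −78 °C; 1 M HCl work-up
Reagents that add atoms: none
Why: Cu(II)–bis(oxazoline)-catalysed Mukaiyama aldol addition to the chelating 1,2-diketone, in which the C2-symmetric square-planar chelate shields one ketone face, so the catalyst sets the C10 tertiary carbinol (R expected with the (R,R)-ligand).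

Step 3
Reactants: 4 S-ethyl (3R)-3-hydroxy-3-methyl-4-oxopentanethioate
Product: 5 (3R)-3-hydroxy-3-methyl-4-oxopentanal
Conditions: Et3SiH, 10% Pd/C, acetone, rt
Reagents that add atoms: none
Why: Fukuyama reduction stops at the aldehyde and leaves the ketone and the tertiary alcohol untouched; the crude aldehyde is used directly.

Step 4
Reactants: 6 3-(methoxymethoxy)prop-1-ene, 7 3-(trimethylsilyl)prop-2-ynal
Product: 9 (3S,4S)-3-(methoxymethoxy)-6-(trimethylsilyl)hex-1-en-5-yn-4-ol, via allylborane 8 (not isolated)
Conditions: s-BuLi, THF, −78 °C; (+)-Ipc2BOMe; BF3·OEt2; then 7, −78 °C; NaBO3·4H2O, THF/H2O, rt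
Reagents that add atoms: none
Why: Brown alkoxyallylboration, in which the (Z)-γ-alkoxyallylborane reacts through a chair transition state to give the syn 1,2-diol monoether and the isopinocampheyl groups select the aldehyde face (C6 S and carbinol S expected from the (+)-reagent).

Step 5
Reactants: 9 (3S,4S)-3-(methoxymethoxy)-6-(trimethylsilyl)hex-1-en-5-yn-4-ol
Product: 10 (3S,4R)-3-(methoxymethoxy)-6-(trimethylsilyl)hex-1-en-5-yn-4-yl benzoate
Conditions: PhCO2H, PPh3, DIAD, THF, 0 °C → rt
Reagents that add atoms: benzoic acid OC(=O)c1ccccc1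
Why: Mitsunobu esterification displaces the oxyphosphonium by SN2 and so inverts the propargylic centre, giving the anti-configured propargylic ester needed for the next step.

Step 6
Reactants: 10 (3S,4R)-3-(methoxymethoxy)-6-(trimethylsilyl)hex-1-en-5-yn-4-yl benzoate, 5 (3R)-3-hydroxy-3-methyl-4-oxopentanal
Product: 12 (3R,5S,6R)-3,5-dihydroxy-6-[(1S)-1-(methoxymethoxy)prop-2-en-1-yl]-3-methyl-8-(trimethylsilyl)oct-7-yn-2-one, via allenylindium reagent 11 (not isolated)
Conditions: Pd(PPh3)4 (5 mol%), InI (1.4 equiv), THF–HMPA (3:1), rt; aq. NH4Cl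
Reagents that add atoms: none
Why: Marshall–Tamaru-type Pd(0)-catalysed umpolung, in which anti-SN2′ oxidative addition and transmetalation give a configurationally defined allenylindium that adds to the aldehyde (not the ketone) through a cyclic SE2′ transition state, so C7 is set with net inversion of the benzoate centre and C8 by the anti preference of the addition (reagent control over the remote C10).

Step 7
Reactants: 12 (3R,5S,6R)-3,5-dihydroxy-6-[(1S)-1-(methoxymethoxy)prop-2-en-1-yl]-3-methyl-8-(trimethylsilyl)oct-7-yn-2-one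
Product: 13 (3R,5S,6R)-3,5-dihydroxy-6-[(1S)-1-(methoxymethoxy)prop-2-en-1-yl]-3-methyloct-7-yn-2-one
Conditions: K2CO3 (cat.), MeOH, 0 °C → rt
Reagents that add atoms: none
Why: Base-catalysed methanolysis cleaves the alkynyl C–Si bond selectively (protodesilylation of a TMS-alkyne).

Step 8
Reactants: 13 (3R,5S,6R)-3,5-dihydroxy-6-[(1S)-1-(methoxymethoxy)prop-2-en-1-yl]-3-methyloct-7-yn-2-one
Product: 14 (3R,5S,6R)-3-hydroxy-6-[(1S)-1-(methoxymethoxy)prop-2-en-1-yl]-3-methyl-2-oxooct-7-yn-5-yl 2-methylprop-2-enoate
Conditions: methacrylic anhydride, Et3N, DMAP (cat.), CH2Cl2, 0 °C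
Reagents that add atoms: methacrylic anhydride CC(=C)C(=O)OC(=O)C(C)=C
Why: DMAP-catalysed acylation takes the secondary C8 hydroxyl, the tertiary α-ketol hydroxyl at C10 being too hindered; acylating O8 before the ester at C12 exists prevents premature γ-lactonisation.

Step 9
Reactants: 14 (3R,5S,6R)-3-hydroxy-6-[(1S)-1-(methoxymethoxy)prop-2-en-1-yl]-3-methyl-2-oxooct-7-yn-5-yl 2-methylprop-2-enoate
Product: 15 methyl (3R,4S,6R)-6-hydroxy-3-[(1S)-1-(methoxymethoxy)prop-2-en-1-yl]-6-methyl-2-methylidene-4-[(2-methylprop-2-enoyl)oxy]-7-oxooctanoate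
Conditions: Pd(OAc)2 (2 mol%), 2-PyPPh2, TsOH (cat.), CO (1–5 bar), MeOH/CH2Cl2, rt → 40 °C
Reagents that add atoms: carbon monoxide [C-]#[O+]; methanol CO
Why: Pd/2-pyridylphosphine-catalysed Markovnikov hydroalkoxycarbonylation of the terminal alkyne (Drent-type methoxycarbonylation) gives the 2-substituted acrylate, while alkenes, esters, the ketone and the MOM ether are inert under these conditions.

Step 10
Reactants: 15 methyl (3R,4S,6R)-6-hydroxy-3-[(1S)-1-(methoxymethoxy)prop-2-en-1-yl]-6-methyl-2-methylidene-4-[(2-methylprop-2-enoyl)oxy]-7-oxooctanoate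
Product: 16 methyl 2-[(5S,6R,7S)-7-[(2R)-2-hydroxy-2-methyl-3-oxobutyl]-5-(methoxymethoxy)-3-methyl-2-oxo-2,5,6,7-tetrahydrooxepin-6-yl]prop-2-enoate
Conditions: Grubbs II (10 mol%), toluene (2 mM), 80 °C
Reagents that add atoms: none
Why: Ring-closing metathesis between the vinyl group and the methacrylate gives the seven-membered α-methyl-α,β-unsaturated lactone, whose ring size enforces the Z (angelate-type) geometry of C4=C5; loss of ethene drives the reaction and the 1,1-disubstituted acrylate does not compete.

Step 11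
Reactants: 16 methyl 2-[(5S,6R,7S)-7-[(2R)-2-hydroxy-2-methyl-3-oxobutyl]-5-(methoxymethoxy)-3-methyl-2-oxo-2,5,6,7-tetrahydrooxepin-6-yl]prop-2-enoate
Product: 20 6-O-methoxymethyl tricyclic core (6S,7R,8S,10R), via nine-membered hydroxy lactone 17 (not isolated), via nine-membered lactone butyrolactone 18 (not isolated), via bridged hemiketal 19 (not isolated)
Conditions: LiHMDS (2.5 equiv), THF, −78 → 0 °C; AcOH; then p-TsOH·H2O (cat.), CH2Cl2, rt
Reagents that add atoms: none
Why: Proposed new method: LiHMDS forms the C10 alkoxide and the C2 methyl-ketone enolate; the alkoxide adds to the lactone carbonyl C3 through a six-membered orthoester-type tetrahedral intermediate (possible because O8 and O10 are 1,3-related), collapse with loss of O8 expands the seven-membered lactone to the nine-membered O10–C3 lactone 17, the released C8 oxygen is trapped as the trans-γ-lactone 18, the enolate then attacks C3 of what is now an α-acyloxy ketone to give hemiketal 19, and acid removes water to give the 3(2H)-furanone. The closest known reaction types are base-mediated 1,3-acyl migration (translactonisation) of diol monoesters and the intramolecular Claisen (Baker–Venkataraman/Dieckmann-type) condensation–dehydration of α-acyloxy ketones to 3(2H)-furanones. Ring closures: the nine-membered ring by ring expansion (two-atom C9–C10 insertion by exo-trig addition–elimination at the acyl carbon), the butyrolactone by 5-exo-trig lactonisation, the furanone by 5-(enolendo)-exo-trig C-acylation followed by dehydration. No permanent stereocentre is created: C6, C7, C8 and C10 come from 16, the Z geometry of C4=C5 is carried over from the seven-membered ring, and the transient hemiketal centre at C3 is fixed by the bridge and then destroyed. The step needs acyl transfer to O10 and C-acylation by C2 rather than O6 participation, conjugate addition or elimination; this is secured by the syn-1,3-diol geometry, the MOM cap on O6, the single enolisable position of the ketone (C10 is quaternary), and the fact that direct attack of the enolate on the seven-membered lactone (seven-membered transition state, then transannular hemiketalisation) leads to the same product.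

Step 12
Reactants: 20 6-O-methoxymethyl tricyclic core (6S,7R,8S,10R)
Product: 21 6-hydroxy tricyclic core (6S,7S,8S,10R)
Conditions: Me2BBr, CH2Cl2, −78 °C; aq. NaHCO3
Reagents that add atoms: none
Why: Bromodimethylborane cleaves the MOM acetal at low temperature by bromide attack at the acetal carbon, leaving the lactone, the enone and the vinylogous ester intact and touching no stereocentre.

Step 13
Reactants: 21 6-hydroxy tricyclic core (6S,7S,8S,10R)
Product: 22 target CNP0293168.1
Conditions: angelic acid, 2,4,6-Cl3C6H2COCl, Et3N, toluene, rt; then 21, toluene, 75 °C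
Reagents that add atoms: angelic acid C/C=C(/C)C(=O)O
Why: Yamaguchi-type esterification through the mixed anhydride, run without a nucleophilic catalyst, acylates the C6 alcohol while keeping the Z geometry of the angeloyl unit.

## Compound list

1 | S-ethyl ethanethioate | CC(=O)SCC | starting material
2 | 1-(ethylsulfanyl)-1-[(trimethylsilyl)oxy]ethene | C=C(O[Si](C)(C)C)SCC | intermediate
3 | butane-2,3-dione | CC(=O)C(C)=O | starting material
4 | S-ethyl (3R)-3-hydroxy-3-methyl-4-oxopentanethioate | CCSC(=O)C[C@@](C(C)=O)(C)O | intermediate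
5 | (3R)-3-hydroxy-3-methyl-4-oxopentanal | O=CC[C@@](C(C)=O)(C)O | intermediate
6 | 3-(methoxymethoxy)prop-1-ene | C=CCOCOC | starting material
7 | 3-(trimethylsilyl)prop-2-ynal | C[Si](C)(C)C#CC=O | starting material
8 | [(2Z)-3-(methoxymethoxy)prop-2-en-1-yl]bis[(1S,2R,3S,5S)-2,6,6-trimethylbicyclo[3.1.1]hept-3-yl]borane | COCO/C=C\CB([C@H]1C[C@H]2C[C@@H]([C@@H]1C)C2(C)C)[C@H]1C[C@H]2C[C@@H]([C@@H]1C)C2(C)C | intermediate
9 | (3S,4S)-3-(methoxymethoxy)-6-(trimethylsilyl)hex-1-en-5-yn-4-ol | C=C[C@H](OCOC)[C@@H](O)C#C[Si](C)(C)C | intermediate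
10 | (3S,4R)-3-(methoxymethoxy)-6-(trimethylsilyl)hex-1-en-5-yn-4-yl benzoate | C=C[C@H](OCOC)[C@H](OC(=O)c1ccccc1)C#C[Si](C)(C)C | intermediate
11 | (benzoato)iodo[(4S)-4-(methoxymethoxy)-1-(trimethylsilyl)hexa-1,2,5-trien-1-yl]indium, allene axis (Ra) from anti-SN2′ | C=C[C@H](OCOC)C([H])=[C@]=C([Si](C)(C)C)[In](I)OC(=O)c1ccccc1 | intermediate
12 | (3R,5S,6R)-3,5-dihydroxy-6-[(1S)-1-(methoxymethoxy)prop-2-en-1-yl]-3-methyl-8-(trimethylsilyl)oct-7-yn-2-one | CC(=O)[C@](C)(O)C[C@H](O)[C@H]([C@@H](OCOC)C=C)C#C[Si](C)(C)C | intermediate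
13 | (3R,5S,6R)-3,5-dihydroxy-6-[(1S)-1-(methoxymethoxy)prop-2-en-1-yl]-3-methyloct-7-yn-2-one | CC(=O)[C@](C)(O)C[C@H](O)[C@H]([C@@H](OCOC)C=C)C#C | intermediate
14 | (3R,5S,6R)-3-hydroxy-6-[(1S)-1-(methoxymethoxy)prop-2-en-1-yl]-3-methyl-2-oxooct-7-yn-5-yl 2-methylprop-2-enoate | CC(=O)[C@](C)(O)C[C@H](OC(=O)C(C)=C)[C@H]([C@@H](OCOC)C=C)C#C | intermediate
15 | methyl (3R,4S,6R)-6-hydroxy-3-[(1S)-1-(methoxymethoxy)prop-2-en-1-yl]-6-methyl-2-methylidene-4-[(2-methylprop-2-enoyl)oxy]-7-oxooctanoate | CC(=O)[C@](C)(O)C[C@H](OC(=O)C(C)=C)[C@H]([C@@H](OCOC)C=C)C(=C)C(=O)OC | intermediate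
16 | methyl 2-[(5S,6R,7S)-7-[(2R)-2-hydroxy-2-methyl-3-oxobutyl]-5-(methoxymethoxy)-3-methyl-2-oxo-2,5,6,7-tetrahydrooxepin-6-yl]prop-2-enoate | CC(=O)[C@](C)(O)C[C@@H]1OC(=O)/C(C)=C\[C@H](OCOC)[C@@H]1C(=C)C(=O)OC | intermediate
17 | nine-membered (Z)-lactone after O8→O10 acyl shift (C10 acetyl, free C8 hydroxyl, C12 methyl ester; centres as in 16) | CC(=O)[C@]1(C)OC(=O)/C(C)=C\[C@H](OCOC)[C@H](C(=C)C(=O)OC)[C@@H](O)C1 | intermediate
18 | nine-membered (Z)-lactone trans-fused to the α-methylene-γ-butyrolactone (C10 acetyl; centres as in 16) | CC(=O)[C@]1(C)OC(=O)/C(C)=C\[C@H](OCOC)[C@@H]2C(=C)C(=O)O[C@H]2C1 | intermediate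
19 | bridged C3 hemiketal of the tricyclic core (3-hydroxy-2,3-dihydrofuranone, 6-O-MOM; hemiketal centre fixed by the bridge) | C=C1C(=O)O[C@H]2C[C@@]3(C)O[C@](O)(CC3=O)/C(C)=C\[C@H](OCOC)[C@H]12 | intermediate
20 | (6S,7R,8S,10R)-3,10-epoxy-6-(methoxymethoxy)-1-oxogermacra-2,4Z,11(13)-trien-12,8-olide | C=C1C(=O)O[C@H]2C[C@@]3(C)OC(=CC3=O)/C(C)=C\[C@H](OCOC)[C@H]12 | intermediate
21 | (6S,7S,8S,10R)-3,10-epoxy-6-hydroxy-1-oxogermacra-2,4Z,11(13)-trien-12,8-olide | C=C1C(=O)O[C@H]2C[C@@]3(C)OC(=CC3=O)/C(C)=C\[C@H](O)[C@H]12 | intermediate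
22 | CNP0293168.1, (6S,7R,8S,10R)-3,10-epoxy-6-[(2Z)-2-methylbut-2-enoyloxy]-1-oxogermacra-2,4Z,11(13)-trien-12,8-olide | C=C1C(=O)O[C@H]2C[C@@]3(C)OC(=CC3=O)/C(C)=C\[C@H](OC(=O)/C(C)=C\C)[C@H]12 | target

## Step count and risks

Total step count: 13. Longest linear sequence: 11 steps (steps 1–3, then 6–13); the second branch (steps 4–5) joins at step 6.

Steps most likely to fail:

1. Step 11 (Proposed new method). Under the strongly basic conditions the substrate may be consumed by γ-deprotonation at C7 with β-elimination, or by conjugate addition of alkoxide or methoxide to the acrylate, before C-acylation occurs; the acyl shift to the tertiary oxygen may also stall. The fallback runs the same ring expansion stepwise with known operations, setting out from 16. Catalytic DBU in toluene should promote the 1,3-acyl migration, and lactonisation of the released C8 hydroxyl pulls the equilibrium, so that the bicyclic α-acyloxy ketone 18 is isolated. Soft enolisation (TMSOTf, Et3N, CH2Cl2, 0 °C) gives the silyl enol ether F1, which is brominated without isolation (NBS, THF, 0 °C) to the bromomethyl ketone F2. Triphenylphosphine in toluene gives the phosphonium bromide F3. Triethylamine in warm toluene then generates the keto-ylide, which undergoes the known intramolecular Wittig olefination of an ester carbonyl to close the furanone; this delivers 20, where the route is rejoined.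

2. Step 10. Initiation on the 1,1-disubstituted methacrylate is slow and the ester prefers the s-trans conformation, so dimerisation or catalyst decay may outrun closure of the trisubstituted olefin. The fallback closes the same bond by intramolecular Horner–Wadsworth–Emmons olefination and sets out from 13. Acylation of the C8 hydroxyl with 2-(diethoxyphosphoryl)propanoic acid (DCC, DMAP) gives the phosphonate ester F4 (epimers at the P-bearing carbon, which converge). Methoxycarbonylation as in step 9 gives the acrylate F5. Selective ozonolysis of the electron-richer vinyl group (O3, CH2Cl2, −78 °C, indicator end-point; Me2S) gives the α-alkoxy aldehyde F6. Masamune–Roush conditions (LiCl, DBU, MeCN, high dilution) then close the seven-membered (Z)-lactone and return to 16.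

3. Step 13. The angeloyl unit may isomerise to the tiglate during activation, and the free C6 alcohol may translactonise (8,12- to 6,12-olide) under the warm, basic acylation conditions. The fallback builds the Z olefin after the ester bond and sets out from 21. Esterification with 2-[bis(2,2,2-trifluoroethoxy)phosphoryl]propanoic acid (DCC, DMAP, CH2Cl2, 0 °C) gives the phosphonate ester F7. Still–Gennari olefination (KHMDS, 18-crown-6, THF, −78 °C; acetaldehyde) then gives the Z-configured 2-methylbut-2-enoate, that is 22.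

Further compounds
F1 | step 11 | silyl enol ether of 18 (1-[(trimethylsilyl)oxy]vinyl group on C10) | C=C(O[Si](C)(C)C)[C@]1(C)OC(=O)/C(C)=C\[C@H](OCOC)[C@@H]2C(=C)C(=O)O[C@H]2C1
F2 | step 11 | bromomethyl ketone of 18 (C2 bromide) | BrCC(=O)[C@]1(C)OC(=O)/C(C)=C\[C@H](OCOC)[C@@H]2C(=C)C(=O)O[C@H]2C1
F3 | step 11 | triphenylphosphonium bromide from F2 | [Br-].O=C(C[P+](c1ccccc1)(c1ccccc1)c1ccccc1)[C@]1(C)OC(=O)/C(C)=C\[C@H](OCOC)[C@@H]2C(=C)C(=O)O[C@H]2C1
F4 | step 10 | 2-(diethoxyphosphoryl)propanoate of 13 at the C8 oxygen (epimers at the P-bearing carbon) | CC(=O)[C@](C)(O)C[C@H](OC(=O)C(C)P(=O)(OCC)OCC)[C@H]([C@@H](OCOC)C=C)C#C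
F5 | step 10 | methyl acrylate from F4 by methoxycarbonylation of the alkyne | CC(=O)[C@](C)(O)C[C@H](OC(=O)C(C)P(=O)(OCC)OCC)[C@H]([C@@H](OCOC)C=C)C(=C)C(=O)OC
F6 | step 10 | C5 aldehyde from F5 by ozonolysis of the vinyl group | CC(=O)[C@](C)(O)C[C@H](OC(=O)C(C)P(=O)(OCC)OCC)[C@H]([C@@H](OCOC)C=O)C(=C)C(=O)OC
F7 | step 13 | 2-[bis(2,2,2-trifluoroethoxy)phosphoryl]propanoate of 21 at the C6 oxygen (epimers at the P-bearing carbon) | C=C1C(=O)O[C@H]2C[C@@]3(C)OC(=CC3=O)/C(C)=C\[C@H](OC(=O)C(C)P(=O)(OCC(F)(F)F)OCC(F)(F)F)[C@H]12
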